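**Plan**
1. Retrosynthesis: the diene is cut at C13–C14 (enol triflate + vinyltin) and the cinnamate C=C is traced back to a saturated acyl chain. The C4–C19 bond is then cut between a 14,15,19-trinorlabda-3,7-diene core and an acyloxymethyl-metal reagent carrying the whole C19–O–acyl unit. C9–C11 (alkylative enone transposition), C3=C4 (metathesis) and C10–C1 (alkylation) lead back to (R)-carvone, which is ring B.
2. Forward: carvone → quaternary C10 by two α′-alkylations → ring A by ring-closing metathesis → side chain on C9 and the C7=C8 bond by transposition chemistry → fragment union at C4 → C2=C3 hydrogenation, 7,8-dihydroxylation, ester dehydrogenation, diene.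
3. Enabling feature: in ring A, C4 is the γ-terminus of the allyl unit C2–C3=C4, and a temporary oxygen on C2 lies on the β face, the face of the C10 methyl. Its 2-(diphenylphosphanyl)benzoate binds the copper reagent and hands the acyloxymethyl group to C4β. This gives the axial C19 that an undirected reagent (α-face attack) would not give.
4. Stereochemistry: C5 from carvone; C10 by alkylation anti to the isopropenyl group; C2 (temporary) by CBS reduction; C4 by 1,3-transfer from C2; C9 by suprafacial hydrogen transfer from a 7α-diazene; C7/C8 by α-face OsO4; the E double bond by selenoxide syn-elimination.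
5. Helpers and their removal: the C2 oxygen leaves in the key step and the C2=C3 bond is hydrogenated. The acyl chain is carried two hydrogens above the cinnamate level because hydrogenation and OsO4 follow the union. Ketal, acetonide and silyl groups come off at the end.

Key step: step 16

Remark: labdane numbering and α/β descriptors (β = face of the C10 methyl) are used for all bicyclic compounds. Carvone carbons C1, C2, C3, C4, C5, C6 become C9, C8, C7, C6, C5, C10, and the isopropenyl carbon becomes C4 (its methyl is C18). TBS = tert-butyldimethylsilyl.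

**Route**

Step 1
Reactants: 1 3-(4-hydroxyphenyl)propanoic acid
Product: 3 3-[4-(TBS-oxy)phenyl]propanoic acid, via bis-silyl ester 2 (not isolated)
Conditions: TBSCl (2.5 equiv), imidazole, DMF, 25 °C; then K2CO3 (cat.), MeOH/H2O, 25 °C; citric acid work-up
Reagents that add atoms: tert-butyldimethylsilyl chloride, CC(C)(C)[Si](C)(C)Cl
Why: Double O-silylation followed by selective solvolysis of the labile silyl ester is the standard silyl protection of a phenolic acid.

Step 2
Reactants: 3 3-[4-(TBS-oxy)phenyl]propanoic acid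
Product: 4 chloromethyl 3-[4-(TBS-oxy)phenyl]propanoate
Conditions: ClCH2OSO2Cl (1.2 equiv), NaHCO3, Bu4NHSO4 (cat.), CH2Cl2/H2O, 0 → 25 °C
Reagents that add atoms: chloromethyl chlorosulfate, ClCOS(=O)(=O)Cl
Why: Phase-transfer O-alkylation of the carboxylate with chloromethyl chlorosulfate (chlorosulfate as leaving group) is the established route to chloromethyl esters.

Step 3
Reactants: 4 chloromethyl 3-[4-(TBS-oxy)phenyl]propanoate
Product: 5 iodomethyl 3-[4-(TBS-oxy)phenyl]propanoate
Conditions: NaI (2 equiv), acetone, 25 °C, dark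
Reagents that add atoms: sodium iodide, [Na+].[I-]
Why: Finkelstein halide exchange driven by precipitation of NaCl, as used for iodomethyl pivalate.

Step 4
Reactants: 6 (R)-(−)-carvone
Product: 8 6-methylcarvone [(5R)-2,6-dimethyl-5-(prop-1-en-2-yl)cyclohex-2-en-1-one; both C6 epimers], via lithium dienolate 7 (not isolated)
Conditions: LiN(iPr)2 (1.1 equiv), THF, −78 °C; MeI, −78 → 0 °C
Reagents that add atoms: iodomethane, CI
Why: Kinetic α′-deprotonation of the cross-conjugated enone and C-methylation (enolate alkylation); the new C6 centre is re-enolised in step 5, so the epimer mixture is used as such.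

Step 5
Reactants: 8 6-methylcarvone
Product: 10 N-methoxy-N-methyl-2-[1,3-dimethyl-2-oxo-6-(prop-1-en-2-yl)cyclohex-3-en-1-yl]acetamide (acetamide arm trans to the isopropenyl group), via lithium enolate 9 (not isolated)
Conditions: LiN(iPr)2 (1.2 equiv), THF, −78 → 0 °C; DMPU, BrCH2C(O)N(OMe)Me, −78 → 0 °C
Reagents that add atoms: 2-bromo-N-methoxy-N-methylacetamide, CON(C)C(=O)CBr
Why: Enolate alkylation of the tetrasubstituted α′-enolate should occur anti to the neighbouring isopropenyl group, the usual course of the second alkylation of carvone, which sets the quaternary centre (future C10: methyl cis, two-carbon arm trans to the isopropenyl group).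

Step 6
Reactants: 10 Weinreb amide
Product: 11 1-[1,3-dimethyl-2-oxo-6-(prop-1-en-2-yl)cyclohex-3-en-1-yl]but-3-en-2-one (configuration as in 10)
Conditions: CH2=CHMgBr (1.3 equiv), THF, −78 → 0 °C; aq. NH4Cl
Reagents that add atoms: vinylmagnesium bromide, C=C[Mg]Br
Why: Weinreb ketone synthesis; the stable magnesium chelate prevents over-addition, and the ring ketone, flanked by the quaternary carbon, is too hindered to compete.

Step 7
Reactants: 11 vinyl ketone
Product: 12 4,8,10-trimethyl-trans-octalin-3,7-diene-2,9-dione (5α-H; 10β-CH3)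
Conditions: second-generation Hoveyda–Grubbs catalyst RuCl2(H2IMes)(=CH-C6H4-2-OiPr) (5 mol%), toluene (0.01 M), 80 °C
Reagents that add atoms: none
Why: Ring-closing metathesis between the vinyl ketone and the isopropenyl group closes ring A as the 4-methyl-3-en-2-one with loss of ethene; the trans ring fusion follows from the trans arrangement fixed in step 5.

Step 8
Reactants: 12 bicyclic dienedione
Product: 13 2β-hydroxy-4,8,10-trimethyl-trans-octalin-3,7-dien-9-one [(2S)-allylic alcohol]
Conditions: (R)-2-methyl-CBS-oxazaborolidine (0.3 equiv), catecholborane (1.5 equiv), toluene, −78 °C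
Reagents that add atoms: none
Why: Corey–Bakshi–Shibata 1,2-reduction of the less hindered ring A enone; catalyst control and substrate control (hydride on the α face, away from the C10 methyl) should both give the 2β alcohol, while the C9 carbonyl is shielded by C10.

Step 9
Reactants: 13 2β-allylic alcohol
Product: 14 2β-(TBS-oxy)-4,8,10-trimethyl-trans-octalin-3,7-dien-9-one
Conditions: TBSCl, imidazole, DMAP (cat.), DMF, 40 °C
Reagents that add atoms: tert-butyldimethylsilyl chloride, CC(C)(C)[Si](C)(C)Cl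
Why: Silyl protection of the secondary allylic alcohol, needed because step 11 is an oxidation.

Step 10
Reactants: 14 silyl ether enone; 15 2-(2-bromoethyl)-2-methyl-1,3-dioxolane
Product: 17 2β-(TBS-oxy)-9-hydroxy-14,15,19-trinorlabda-3,7-dien-13-one 13-ethylene ketal (C9 configuration immaterial), via Grignard reagent 16 (not isolated)
Conditions: 15, Mg, THF, 40 °C; then CeCl3 (anhydrous, 1.5 equiv), THF, −78 °C; 14, −78 → 0 °C; aq. NH4Cl
Reagents that add atoms: none
Why: Organocerium (Imamoto) 1,2-addition to the hindered, non-enolisable C9 enone carbonyl; the new carbinol centre is destroyed in step 11, so its configuration does not matter.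

Step 11
Reactants: 17 tertiary allylic alcohol
Product: 18 2β-(TBS-oxy)-14,15,19-trinorlabda-3,8-diene-7,13-dione 13-ethylene ketal
Conditions: pyridinium chlorochromate (C5H5NH)[CrO3Cl] (2.5 equiv), NaOAc, 4 Å molecular sieves, CH2Cl2, 25 °C
Reagents that add atoms: pyridinium chlorochromate, [O-][Cr](=O)(=O)Cl.c1cc[nH+]cc1
Why: Babler–Dauben oxidative 1,3-transposition of the tertiary allylic alcohol moves the oxygen to C7 and leaves the side chain on the C8=C9 double bond, a sequence well known for carvone-derived carbinols.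

Step 12
Reactants: 18 transposed enone
Product: 19 7β-hydroxy-2β-(TBS-oxy)-14,15,19-trinorlabda-3,8-dien-13-one ethylene ketal
Conditions: NaBH4, CeCl3·7H2O, MeOH, −40 °C
Reagents that add atoms: none
Why: Luche 1,2-reduction; axial hydride delivery on the unhindered α face should give the equatorial 7β alcohol.

Step 13
Reactants: 19 7β-allylic alcohol
Product: 22 2β-(TBS-oxy)-14,15,19-trinorlabda-3,7-dien-13-one ethylene ketal (9α-H), via sulfonylhydrazine 20 (not isolated), via allylic diazene 21 (not isolated)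
Conditions: PPh3, diethyl azodicarboxylate, 2-nitrobenzenesulfonylhydrazide, N-methylmorpholine, −30 °C; then 25 °C
Reagents that add atoms: none
Why: Myers reductive 1,3-transposition: Mitsunobu displacement inverts C7, loss of the sulfinate gives the 7α-diazene, and its retro-ene loss of N2 delivers hydrogen suprafacially to the α face of C9, which sets 9α-H and places the double bond at C7=C8.

Step 14
Reactants: 22 silyl ether diene
Product: 23 2β-hydroxy-14,15,19-trinorlabda-3,7-dien-13-one ethylene ketal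
Conditions: Bu4NF, THF, 25 °C
Reagents that add atoms: none
Why: Fluoride desilylation frees the 2β-hydroxyl for the directing ester.

Step 15
Reactants: 23 2β-allylic alcohol
Product: 24 2β-[2-(diphenylphosphanyl)benzoyloxy]-14,15,19-trinorlabda-3,7-dien-13-one ethylene ketal
Conditions: 2-(Ph2P)C6H4CO2H, DCC, DMAP (cat.), CH2Cl2, 25 °C, argon
Reagents that add atoms: 2-(diphenylphosphanyl)benzoic acid, OC(=O)c1ccccc1P(c1ccccc1)c1ccccc1
Why: Steglich esterification installs the reagent-directing leaving group on the 2β oxygen with retention at C2.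

Step 16
Reactants: 24 allylic 2-(diphenylphosphanyl)benzoate; 5 iodomethyl 3-[4-(TBS-oxy)phenyl]propanoate
Product: 27 19-{3-[4-(TBS-oxy)phenyl]propanoyloxy}-14,15-dinorlabda-2,7-dien-13-one ethylene ketal (C19 on the β face; 4α-CH3), via organozinc iodide 25 (not isolated), via organocopper reagent 26 (not isolated)
Conditions: 5, Zn dust, LiCl, THF, 25 °C; CuBr·SMe2 (1.0 equiv), −30 °C; then 24, Et2O/THF, −30 → 25 °C, argon
Reagents that add atoms: none
Why: Proposed new method: zinc inserts into the carbon–iodine bond of 5 to give the carbonyl-chelated α-acyloxymethylzinc iodide 25, CuBr·SMe2 converts it into the monovalent organocopper 26, and the phosphine of the 2β-ester of 24 binds this copper, so that oxidative addition into the allylic C2–O bond and reductive elimination from the resulting trivalent σ-allyl copper take place intramolecularly at C4, on the face of the departing carboxylate. The closest known reaction type is the copper-mediated syn-SN2′ allylic substitution directed by an ortho-diphenylphosphanylbenzoate leaving group (Grignard and diorganozinc nucleophiles, quaternary centres with 1,3-chirality transfer), together with the known SN2′ allylation chemistry of (pivaloyloxy)methylzinc and -copper reagents; new here is an α-acyloxymethyl nucleophile in the directed mode on a ring-fused, γ,γ-disubstituted cyclohexenyl ester. No ring is closed; the only cyclic element is the transient P–Cu chelate, which is lost with the leaving group. The single new stereocentre, C4, is controlled by the C2 carbinol centre set in step 8: syn delivery places C19 on the β face, cis to the C10 methyl (axial), and leaves the C4 methyl α. The step needs γ- over α-substitution and syn over anti attack, because an undirected reagent would attack C4 from the open α face or substitute at C2; the pseudoaxial 2β C–O bond aligned with the C3=C4 π system, the strongly copper-binding phosphine and a cyanide-free ethereal medium, in which unbound copper reagent is sluggish, are meant to secure this. The ester α-hydrogens, the ketal and the C7=C8 bond should be inert to the zinc and copper species.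

Step 17
Reactants: 27 coupled 2,7-diene
Product: 28 19-{3-[4-(TBS-oxy)phenyl]propanoyloxy}-14,15-dinorlabd-7-en-13-one ethylene ketal
Conditions: H2 (1 atm), RhCl(PPh3)3 (10 mol%), benzene/EtOH, 25 °C
Reagents that add atoms: none
Why: Homogeneous hydrogenation with Wilkinson's catalyst should reduce the cis-disubstituted C2=C3 bond and leave the hindered trisubstituted C7=C8 bond.

Step 18
Reactants: 28 labd-7-ene ester
Product: 29 7α,8α-dihydroxy-19-{3-[4-(TBS-oxy)phenyl]propanoyloxy}-14,15-dinorlabdan-13-one ethylene ketal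
Conditions: OsO4 (5 mol%), N-methylmorpholine N-oxide, acetone/H2O, 25 °C
Reagents that add atoms: osmium tetroxide, O=[Os](=O)(=O)=O; N-methylmorpholine N-oxide, C[N+]1([O-])CCOCC1; water, O
Why: Upjohn syn-dihydroxylation from the α face, opposite the axial C10 methyl, should give the 7α,8α-cis-diol.

Step 19
Reactants: 29 7α,8α-diol
Product: 30 7α,8α-O-isopropylidene derivative of 29
Conditions: 2-methoxypropene, PPTS (cat.), CH2Cl2, 0 °C
Reagents that add atoms: 2-methoxypropene, COC(C)=C
Why: Acetonide formation on the cis-diol under anhydrous kinetic conditions that leave the side-chain dioxolane untouched.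

Step 20
Reactants: 30 acetonide ester
Product: 34 19-{(E)-3-[4-(TBS-oxy)phenyl]prop-2-enoyloxy}-7α,8α-isopropylidenedioxy-14,15-dinorlabdan-13-one ethylene ketal, via lithium ester enolate 31 (not isolated), via α-phenylselanyl ester 32 (not isolated), via selenoxide 33 (not isolated)
Conditions: LiN(iPr)2 (1.2 equiv), THF, −78 °C; PhSeBr, −78 °C; then 30% H2O2, pyridine, CH2Cl2, 0 → 25 °C
Reagents that add atoms: none
Why: Reich–Sharpless α-selenenylation and selenoxide syn-elimination toward the benzylic hydrogens should give the conjugated (E)-cinnamate.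

Step 21
Reactants: 34 cinnamate ketal
Product: 35 19-{(E)-3-[4-(TBS-oxy)phenyl]prop-2-enoyloxy}-7α,8α-isopropylidenedioxy-14,15-dinorlabdan-13-one
Conditions: PPTS, acetone/H2O (20:1), 55 °C
Reagents that add atoms: water, O
Why: Acid-catalysed ketal exchange and hydrolysis in acetone frees the methyl ketone, while the acetonide is held by the large excess of acetone.

Step 22
Reactants: 35 methyl ketone
Product: 37 13-(trifluoromethanesulfonyloxy)-14,15-dinorlabd-13(16)-ene bearing the 7α,8α-acetonide and the 19-(E)-4-(TBS-oxy)cinnamate, via potassium enolate 36 (not isolated)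
Conditions: KN(SiMe3)2 (1.1 equiv), THF, −78 °C; PhNTf2, −78 → 0 °C
Reagents that add atoms: N-phenylbis(trifluoromethanesulfonimide), O=S(=O)(N(c1ccccc1)S(=O)(=O)C(F)(F)F)C(F)(F)F
Why: Kinetic enolate formation at the methyl group and O-triflation; the cinnamate has no α-hydrogen to compete.

Step 23
Reactants: 37 protected enol triflate
Product: 38 7α,8α-dihydroxy-13-(trifluoromethanesulfonyloxy)-14,15-dinorlabd-13(16)-en-19-yl (E)-4-hydroxycinnamate
Conditions: 48% aq. HF, MeCN, 0 → 25 °C
Reagents that add atoms: none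
Why: Aqueous HF should cleave the aryl silyl ether and hydrolyse the acetonide in one operation (global deprotection) before the acid-sensitive diene exists; enol triflate and ester tolerate it.

Step 24
Reactants: 38 enol triflate triol
Product: 39 7α,8α-dihydroxylabda-13(16),14-dien-19-yl (E)-4-hydroxycinnamate (CNP0254560.2)
Conditions: CH2=CHSnBu3 (1.5 equiv), Pd(PPh3)4 (5 mol%), LiCl (3 equiv), THF, 60 °C
Reagents that add atoms: tributyl(vinyl)stannane, C=C[Sn](CCCC)(CCCC)CCCC
Why: Stille coupling of the enol triflate builds the 2-substituted buta-1,3-diene as the last step and tolerates the free phenol and diol.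

**Compound list**
1 | 3-(4-hydroxyphenyl)propanoic acid | OC(=O)CCc1ccc(O)cc1 | starting material
2 | TBS 3-[4-(TBS-oxy)phenyl]propanoate | CC(C)(C)[Si](C)(C)OC(=O)CCc1ccc(O[Si](C)(C)C(C)(C)C)cc1 | intermediate
3 | 3-[4-(TBS-oxy)phenyl]propanoic acid | OC(=O)CCc1ccc(O[Si](C)(C)C(C)(C)C)cc1 | intermediate
4 | chloromethyl 3-[4-(TBS-oxy)phenyl]propanoate | ClCOC(=O)CCc1ccc(O[Si](C)(C)C(C)(C)C)cc1 | intermediate
5 | iodomethyl 3-[4-(TBS-oxy)phenyl]propanoate | ICOC(=O)CCc1ccc(O[Si](C)(C)C(C)(C)C)cc1 | intermediate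
6 | (R)-(−)-carvone | O=C1C(C)=CC[C@@H](C(C)=C)C1 | starting material
7 | lithium dienolate of carvone (O–Li on C1, C1=C6) | [Li]OC1=C[C@H](C(C)=C)CC=C1C | intermediate
8 | 6-methylcarvone, (5R), both C6 epimers | O=C1C(C)=CC[C@@H](C(C)=C)C1C | intermediate
9 | lithium enolate of 6-methylcarvone | [Li]OC1=C(C)[C@H](C(C)=C)CC=C1C | intermediate
10 | N-methoxy-N-methyl-2-[1,3-dimethyl-2-oxo-6-(prop-1-en-2-yl)cyclohex-3-en-1-yl]acetamide, acetamide arm trans to isopropenyl | O=C1C(C)=CC[C@@H](C(C)=C)[C@]1(C)CC(=O)N(C)OC | intermediate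
11 | 1-[1,3-dimethyl-2-oxo-6-(prop-1-en-2-yl)cyclohex-3-en-1-yl]but-3-en-2-one | O=C1C(C)=CC[C@@H](C(C)=C)[C@]1(C)CC(=O)C=C | intermediate
12 | 4,8,10-trimethyl-trans-octalin-3,7-diene-2,9-dione (5α-H, 10β-CH3) | O=C1C(C)=CC[C@H]2C(C)=CC(=O)C[C@@]21C | intermediate
13 | 2β-hydroxy-4,8,10-trimethyl-trans-octalin-3,7-dien-9-one | O=C1C(C)=CC[C@H]2C(C)=C[C@@H](O)C[C@@]21C | intermediate
14 | 2β-(TBS-oxy)-4,8,10-trimethyl-trans-octalin-3,7-dien-9-one | O=C1C(C)=CC[C@H]2C(C)=C[C@@H](O[Si](C)(C)C(C)(C)C)C[C@@]21C | intermediate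
15 | 2-(2-bromoethyl)-2-methyl-1,3-dioxolane | CC1(CCBr)OCCO1 | starting material
16 | [2-(2-methyl-1,3-dioxolan-2-yl)ethyl]magnesium bromide | CC1(CC[Mg]Br)OCCO1 | intermediate
17 | 2β-(TBS-oxy)-9-hydroxy-14,15,19-trinorlabda-3,7-dien-13-one ethylene ketal (C9 epimers) | OC1(CCC3(C)OCCO3)C(C)=CC[C@H]2C(C)=C[C@@H](O[Si](C)(C)C(C)(C)C)C[C@@]21C | intermediate
18 | 2β-(TBS-oxy)-14,15,19-trinorlabda-3,8-diene-7,13-dione 13-ethylene ketal | CC3(OCCO3)CCC1=C(C)C(=O)C[C@H]2C(C)=C[C@@H](O[Si](C)(C)C(C)(C)C)C[C@@]21C | intermediate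
19 | 7β-hydroxy-2β-(TBS-oxy)-14,15,19-trinorlabda-3,8-dien-13-one ethylene ketal | CC3(OCCO3)CCC1=C(C)[C@@H](O)C[C@H]2C(C)=C[C@@H](O[Si](C)(C)C(C)(C)C)C[C@@]21C | intermediate
20 | 7α-[1-(2-nitrobenzenesulfonyl)hydrazinyl] analogue of 19 | CC3(OCCO3)CCC1=C(C)[C@H](N(N)S(=O)(=O)c4ccccc4[N+](=O)[O-])C[C@H]2C(C)=C[C@@H](O[Si](C)(C)C(C)(C)C)C[C@@]21C | intermediate
21 | 7α-diazenyl analogue of 19 (allylic diazene) | CC3(OCCO3)CCC1=C(C)[C@H](N=N)C[C@H]2C(C)=C[C@@H](O[Si](C)(C)C(C)(C)C)C[C@@]21C | intermediate
22 | 2β-(TBS-oxy)-14,15,19-trinorlabda-3,7-dien-13-one ethylene ketal (9α-H) | CC3(OCCO3)CC[C@H]1C(C)=CC[C@H]2C(C)=C[C@@H](O[Si](C)(C)C(C)(C)C)C[C@@]21C | intermediate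
23 | 2β-hydroxy-14,15,19-trinorlabda-3,7-dien-13-one ethylene ketal | CC3(OCCO3)CC[C@H]1C(C)=CC[C@H]2C(C)=C[C@@H](O)C[C@@]21C | intermediate
24 | 2β-[2-(diphenylphosphanyl)benzoyloxy]-14,15,19-trinorlabda-3,7-dien-13-one ethylene ketal | CC3(OCCO3)CC[C@H]1C(C)=CC[C@H]2C(C)=C[C@@H](OC(=O)c4ccccc4P(c4ccccc4)c4ccccc4)C[C@@]21C | intermediate
25 | {3-[4-(TBS-oxy)phenyl]propanoyloxy}methylzinc iodide | I[Zn]COC(=O)CCc1ccc(O[Si](C)(C)C(C)(C)C)cc1 | intermediate
26 | {3-[4-(TBS-oxy)phenyl]propanoyloxy}methylcopper (zinc halide complex) | [Cu]COC(=O)CCc1ccc(O[Si](C)(C)C(C)(C)C)cc1 | intermediate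
27 | 19-{3-[4-(TBS-oxy)phenyl]propanoyloxy}-14,15-dinorlabda-2,7-dien-13-one ethylene ketal | CC3(OCCO3)CC[C@H]1C(C)=CC[C@H]2[C@@](C)(COC(=O)CCc4ccc(O[Si](C)(C)C(C)(C)C)cc4)C=CC[C@@]21C | intermediate
28 | 19-{3-[4-(TBS-oxy)phenyl]propanoyloxy}-14,15-dinorlabd-7-en-13-one ethylene ketal | CC3(OCCO3)CC[C@H]1C(C)=CC[C@H]2[C@@](C)(COC(=O)CCc4ccc(O[Si](C)(C)C(C)(C)C)cc4)CCC[C@@]21C | intermediate
29 | 7α,8α-dihydroxy-19-{3-[4-(TBS-oxy)phenyl]propanoyloxy}-14,15-dinorlabdan-13-one ethylene ketal | CC3(OCCO3)CC[C@H]1[C@](C)(O)[C@H](O)C[C@H]2[C@@](C)(COC(=O)CCc4ccc(O[Si](C)(C)C(C)(C)C)cc4)CCC[C@@]21C | intermediate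
30 | 7α,8α-O-isopropylidene derivative of 29 | CC3(OCCO3)CC[C@H]1[C@]4(C)OC(C)(C)O[C@@H]4C[C@H]2[C@@](C)(COC(=O)CCc5ccc(O[Si](C)(C)C(C)(C)C)cc5)CCC[C@@]21C | intermediate
31 | lithium ester enolate of 30 | CC3(OCCO3)CC[C@H]1[C@]4(C)OC(C)(C)O[C@@H]4C[C@H]2[C@@](C)(COC(O[Li])=CCc5ccc(O[Si](C)(C)C(C)(C)C)cc5)CCC[C@@]21C | intermediate
32 | α-phenylselanyl ester of 30 (both α-epimers) | CC3(OCCO3)CC[C@H]1[C@]4(C)OC(C)(C)O[C@@H]4C[C@H]2[C@@](C)(COC(=O)C([Se]c6ccccc6)Cc5ccc(O[Si](C)(C)C(C)(C)C)cc5)CCC[C@@]21C | intermediate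
33 | selenoxide of 32 | CC3(OCCO3)CC[C@H]1[C@]4(C)OC(C)(C)O[C@@H]4C[C@H]2[C@@](C)(COC(=O)C([Se](=O)c6ccccc6)Cc5ccc(O[Si](C)(C)C(C)(C)C)cc5)CCC[C@@]21C | intermediate
34 | 19-{(E)-3-[4-(TBS-oxy)phenyl]prop-2-enoyloxy}-7α,8α-isopropylidenedioxy-14,15-dinorlabdan-13-one ethylene ketal | CC3(OCCO3)CC[C@H]1[C@]4(C)OC(C)(C)O[C@@H]4C[C@H]2[C@@](C)(COC(=O)/C=C/c5ccc(O[Si](C)(C)C(C)(C)C)cc5)CCC[C@@]21C | intermediate
35 | 19-{(E)-3-[4-(TBS-oxy)phenyl]prop-2-enoyloxy}-7α,8α-isopropylidenedioxy-14,15-dinorlabdan-13-one | CC(=O)CC[C@H]1[C@]4(C)OC(C)(C)O[C@@H]4C[C@H]2[C@@](C)(COC(=O)/C=C/c5ccc(O[Si](C)(C)C(C)(C)C)cc5)CCC[C@@]21C | intermediate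
36 | potassium enolate of 35 (terminal) | [K]OC(=C)CC[C@H]1[C@]4(C)OC(C)(C)O[C@@H]4C[C@H]2[C@@](C)(COC(=O)/C=C/c5ccc(O[Si](C)(C)C(C)(C)C)cc5)CCC[C@@]21C | intermediate
37 | 13-(trifluoromethanesulfonyloxy)-14,15-dinorlabd-13(16)-ene with 7α,8α-acetonide and 19-(E)-4-(TBS-oxy)cinnamate | C=C(OS(=O)(=O)C(F)(F)F)CC[C@H]1[C@]4(C)OC(C)(C)O[C@@H]4C[C@H]2[C@@](C)(COC(=O)/C=C/c5ccc(O[Si](C)(C)C(C)(C)C)cc5)CCC[C@@]21C | intermediate
38 | 7α,8α-dihydroxy-13-(trifluoromethanesulfonyloxy)-14,15-dinorlabd-13(16)-en-19-yl (E)-4-hydroxycinnamate | C=C(OS(=O)(=O)C(F)(F)F)CC[C@H]1[C@](C)(O)[C@H](O)C[C@H]2[C@@](C)(COC(=O)/C=C/c3ccc(O)cc3)CCC[C@@]21C | intermediate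
39 | 7α,8α-dihydroxylabda-13(16),14-dien-19-yl (E)-4-hydroxycinnamate (CNP0254560.2) | C=CC(=C)CC[C@H]1[C@](C)(O)[C@H](O)C[C@H]2[C@@](C)(COC(=O)/C=C/c3ccc(O)cc3)CCC[C@@]21C | target

**Step count**
Total: 24 steps. Longest linear sequence: 21 steps (steps 4 to 24, from (R)-carvone). Steps 1 to 3 form the side branch that enters at step 16.

**Steps most likely to fail**

1. Step 16 (proposed method). The copper reagent may react without guidance by the phosphine, which would mean anti attack on the α face of C4 or direct substitution at C2. The α-acyloxymethyl metal species may also decompose before it is transferred. The fallback uses known chemistry and replaces the fragment coupling by a sigmatropic delivery from the same oxygen. It sets out from allylic alcohol 23. O-Alkylation with Bu3SnCH2I (KH, 18-crown-6, THF) should give the stannylmethyl ether F1. Tin–lithium exchange (n-BuLi, THF, −78 °C) triggers the Wittig–Still [2,3]-shift, which carries the CH2O unit suprafacially from the 2β oxygen to C4β and should give the C19 alcohol F2 with the C2=C3 bond. Hydrogenation (H2, RhCl(PPh3)3) should give the saturated C19 alcohol F3. Steglich esterification of F3 with acid 3 (DCC, DMAP) comes back to the route at compound 28.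

2. Step 13. Inversion at C7 may be incomplete (competing SN2′ displacement or elimination in the Mitsunobu stage), or step 12 may deliver the wrong C7 epimer; either would erode the facial transfer of hydrogen to C9. The fallback replaces the diazene route by a dissolving-metal route. It sets out from enone 18. Li/NH3 (THF, t-BuOH 1 equiv, −78 °C) should protonate C9 axially from the α face and give the lithium enolate F4, which is trapped in the same flask with PhNTf2 as the enol triflate F5. Reduction of F5 with Pd(OAc)2/PPh3, Bu3N and HCO2H (DMF, 60 °C) removes the triflate and comes back to the route at compound 22.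

3. Step 5. C-Alkylation of the hindered tetrasubstituted enolate by the α-bromo amide may be slow, so that O-alkylation or proton transfer takes over. The fallback uses a more reactive ester electrophile and makes the amide afterwards. It sets out from 8. LiN(iPr)2 and then tert-butyl bromoacetate should give the tert-butyl ester F6, with the arm trans to the isopropenyl group. CF3CO2H in CH2Cl2 gives the acid F7. Coupling of F7 with MeNHOMe·HCl (EDC·HCl, Et3N) comes back to the route at compound 10.

Further compounds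
F1 | step 16 | 2β-(tributylstannylmethoxy)-14,15,19-trinorlabda-3,7-dien-13-one ethylene ketal | CC3(OCCO3)CC[C@H]1C(C)=CC[C@H]2C(C)=C[C@@H](OC[Sn](CCCC)(CCCC)CCCC)C[C@@]21C
F2 | step 16 | 19-hydroxy-14,15-dinorlabda-2,7-dien-13-one ethylene ketal | CC3(OCCO3)CC[C@H]1C(C)=CC[C@H]2[C@@](C)(CO)C=CC[C@@]21C
F3 | step 16 | 19-hydroxy-14,15-dinorlabd-7-en-13-one ethylene ketal | CC3(OCCO3)CC[C@H]1C(C)=CC[C@H]2[C@@](C)(CO)CCC[C@@]21C
F4 | step 13 | lithium 7-enolate of 2β-(TBS-oxy)-14,15,19-trinorlabd-3-ene-7,13-dione 13-ethylene ketal (9α-H) | CC3(OCCO3)CC[C@H]1C(C)=C(O[Li])C[C@H]2C(C)=C[C@@H](O[Si](C)(C)C(C)(C)C)C[C@@]21C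
F5 | step 13 | 7-(trifluoromethanesulfonyloxy)-2β-(TBS-oxy)-14,15,19-trinorlabda-3,7-dien-13-one ethylene ketal | CC3(OCCO3)CC[C@H]1C(C)=C(OS(=O)(=O)C(F)(F)F)C[C@H]2C(C)=C[C@@H](O[Si](C)(C)C(C)(C)C)C[C@@]21C
F6 | step 5 | tert-butyl 2-[1,3-dimethyl-2-oxo-6-(prop-1-en-2-yl)cyclohex-3-en-1-yl]acetate | O=C1C(C)=CC[C@@H](C(C)=C)[C@]1(C)CC(=O)OC(C)(C)C
F7 | step 5 | 2-[1,3-dimethyl-2-oxo-6-(prop-1-en-2-yl)cyclohex-3-en-1-yl]acetic acid | O=C1C(C)=CC[C@@H](C(C)=C)[C@]1(C)CC(=O)O
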